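**Strategy.** Everything rests on forming the O–C3 bond of the oxolane ring (O, C3, C4, C5, C6). The key step exploits the fact that C3 is tertiary, allylic to the C1=C2 bromovinyl group and flanked by oxygen-bearing C4: a C3–C4 oxirane is opened at C3 by the C6 hydroxyl, 5-endo, with inversion. This one operation closes the ring, sets the quaternary centre C3 and leaves the C4 hydroxyl trans to the bromovinyl arm, ready for chloride to enter with inversion. The precursor is an open-chain (E)-bromovinyl epoxy alcohol: a (2R,3R)-oxirane from a Sharpless epoxidation, a free (S)-carbinol at C6 from an asymmetric allylation, and an isopropenyl group that later becomes C7–C9.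

Key step: step 9

Remark: atoms are labelled along the open chain, C1 (CHBr), C2, C3 (ring carbon, methyl C10), C4 (CHCl), C5, C6 (ring CH), C7 (CBr, methyl C9), C8 (CH2Cl); (−)-B-allyldiisopinocampheylborane is assumed to be bought as its pentane solution.

Step 1
Reactants: 1 methacrolein; 2 (−)-B-allyldiisopinocampheylborane
Product: 4 (S)-2-methylhexa-1,5-dien-3-ol, via borinate ester 3 (not isolated)
Conditions: Et2O, −78 °C; then NaOH (3 M aq.), H2O2 (30%), 0 °C → rt
Reagents that add atoms: none
Why: Brown allylboration through a chair six-membered transition state in which the isopinocampheyl groups from (+)-α-pinene send the allyl group to the Si face of the aldehyde, which sets the C6 carbinol as S, and oxidative work-up frees the alcohol.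

Step 2
Reactants: 4 (S)-2-methylhexa-1,5-dien-3-ol
Product: 5 (S)-tert-butyldimethyl[(2-methylhexa-1,5-dien-3-yl)oxy]silane
Conditions: TBSCl, imidazole, DMF, rt
Reagents that add atoms: tert-butyldimethylsilyl chloride, CC(C)(C)[Si](C)(C)Cl
Why: Silyl ether formation masks the C6 hydroxyl, so that the isopropenyl alkene is no longer part of an allylic alcohol in the epoxidation and the oxygen cannot reach the oxirane before step 9.

Step 3
Reactants: 5 (S)-tert-butyldimethyl[(2-methylhexa-1,5-dien-3-yl)oxy]silane; 1 methacrolein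
Product: 6 (2E,5S)-5-[(tert-butyldimethylsilyl)oxy]-2,6-dimethylhepta-2,6-dienal
Conditions: 1 (5 equiv), second-generation Hoveyda–Grubbs catalyst (5 mol %), CH2Cl2, 40 °C
Reagents that add atoms: none
Why: Olefin cross-metathesis in which only the unhindered terminal vinyl group enters the cycle (the isopropenyl group beside the silyloxy carbon is too hindered and ring closure would need a cyclobutene), the trisubstituted enal forming as the thermodynamically favoured E isomer.

Step 4
Reactants: 6 (2E,5S)-5-[(tert-butyldimethylsilyl)oxy]-2,6-dimethylhepta-2,6-dienal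
Product: 7 (2E,5S)-5-[(tert-butyldimethylsilyl)oxy]-2,6-dimethylhepta-2,6-dien-1-ol
Conditions: NaBH4, CeCl3·7H2O, MeOH, 0 °C
Reagents that add atoms: none
Why: Luche 1,2-reduction of the enal gives the allylic alcohol without touching the alkenes or the silyl ether.

Step 5
Reactants: 7 (2E,5S)-5-[(tert-butyldimethylsilyl)oxy]-2,6-dimethylhepta-2,6-dien-1-ol
Product: 8 [(2R,3R)-3-[(2S)-2-[(tert-butyldimethylsilyl)oxy]-3-methylbut-3-en-1-yl]-2-methyloxiran-2-yl]methanol
Conditions: Ti(OiPr)4 (10 mol %), D-(−)-diethyl tartrate (12 mol %), t-BuOOH, 4 Å MS, CH2Cl2, −20 °C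
Reagents that add atoms: tert-butyl hydroperoxide, CC(C)(C)OO
Why: Sharpless asymmetric epoxidation, in which only the allylic alcohol binds titanium and the D-(−)-tartrate catalyst delivers oxygen to the face that gives the (2R,3R)-oxirane (the L-(+)-ester gives 2S,3S with E-2-methylalk-2-en-1-ols), syn addition keeping C5 cis to methyl C10 and the catalyst overriding the remote C6 centre.

Step 6
Reactants: 8 [(2R,3R)-3-[(2S)-2-[(tert-butyldimethylsilyl)oxy]-3-methylbut-3-en-1-yl]-2-methyloxiran-2-yl]methanol
Product: 9 (2S,3R)-3-[(2S)-2-[(tert-butyldimethylsilyl)oxy]-3-methylbut-3-en-1-yl]-2-methyloxirane-2-carbaldehyde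
Conditions: TEMPO (10 mol %), PhI(OAc)2, CH2Cl2, rt
Reagents that add atoms: none
Why: TEMPO-catalysed oxidation of the primary alcohol with PhI(OAc)2 as terminal oxidant is mild enough for the oxirane, and the aldehyde has no α-hydrogen and cannot epimerise.

Step 7
Reactants: 9 (2S,3R)-3-[(2S)-2-[(tert-butyldimethylsilyl)oxy]-3-methylbut-3-en-1-yl]-2-methyloxirane-2-carbaldehyde; 10 bromoform
Product: 11 tert-butyl{[(2S)-1-[(2R,3R)-3-[(E)-2-bromoethenyl]-3-methyloxiran-2-yl]-3-methylbut-3-en-2-yl]oxy}dimethylsilane
Conditions: CHBr3 (10), CrBr2 (anhydrous), THF, rt → 40 °C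
Reagents that add atoms: none
Why: Takai olefination, in which the geminal dichromium species from bromoform adds to the aldehyde and anti-elimination gives the E-bromoalkene, favoured further by the bulky quaternary α-carbon, CrBr2 being used so that no chloro-olefin can arise by halide exchange.

Step 8
Reactants: 11 tert-butyl{[(2S)-1-[(2R,3R)-3-[(E)-2-bromoethenyl]-3-methyloxiran-2-yl]-3-methylbut-3-en-2-yl]oxy}dimethylsilane
Product: 12 (2S)-1-[(2R,3R)-3-[(E)-2-bromoethenyl]-3-methyloxiran-2-yl]-3-methylbut-3-en-2-ol
Conditions: Bu4NF, AcOH, THF, 0 °C → rt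
Reagents that add atoms: none
Why: Fluoride desilylation, buffered with acetic acid so that the alkoxide neither attacks the oxirane nor eliminates HBr from the bromoalkene, frees the C6 hydroxyl only one step before it is needed.

Step 9
Reactants: 12 (2S)-1-[(2R,3R)-3-[(E)-2-bromoethenyl]-3-methyloxiran-2-yl]-3-methylbut-3-en-2-ol
Product: 13 (2S,3R,5S)-2-[(E)-2-bromoethenyl]-2-methyl-5-(prop-1-en-2-yl)oxolan-3-ol
Conditions: (+)-10-camphorsulfonic acid (10 mol %), CH2Cl2, −40 → 0 °C
Reagents that add atoms: none
Why: Protonation of the oxirane oxygen lengthens the C3–O bond, whose developing positive charge is carried by the tertiary carbon and the adjacent C1=C2 π system, and the C6 hydroxyl displaces that oxygen from the rear in a borderline SN2 opening. The closest known reaction type is the acid-catalysed endo-selective opening of vinyl epoxides by a tethered alcohol. The oxolane ring (O, C3, C4, C5, C6) closes in the 5-endo mode at the epoxide, the only alternative being 4-exo attack at C4 to a strained oxetane. The new stereocentre C3 arises by inversion of the epoxide carbon, so it is dictated by the (2R,3R)-oxirane of step 5; C4 and C6 are untouched, which puts the C4 hydroxyl trans to both arms and the bromovinyl and isopropenyl arms cis. The step needs attack at C3 and clean inversion in place of free ionisation; the tertiary allylic C3, the three-atom tether, the bromine-damped donor ability of the alkene, the catalytic non-nucleophilic acid, the non-polar solvent and the low temperature should secure both.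

Step 10
Reactants: 13 (2S,3R,5S)-2-[(E)-2-bromoethenyl]-2-methyl-5-(prop-1-en-2-yl)oxolan-3-ol
Product: 15 (2S,3S,5S)-2-[(E)-2-bromoethenyl]-3-chloro-2-methyl-5-(prop-1-en-2-yl)oxolane, via C4 triflate 14 (not isolated)
Conditions: Tf2O, pyridine, CH2Cl2, −20 °C; then Bu4NCl, toluene, 0 °C → rt
Reagents that add atoms: tetrabutylammonium chloride, CCCC[N+](CCCC)(CCCC)CCCC.[Cl-]; trifluoromethanesulfonic anhydride, O=S(=O)(OS(=O)(=O)C(F)(F)F)C(F)(F)F (kept only in 14)
Why: Sulfonate displacement (SN2), in which the β-alkoxy triflate resists ionisation and soluble chloride enters from the face opposite the leaving group, inverting C4 and placing chlorine cis to the bromovinyl arm.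

Step 11
Reactants: 15 (2S,3S,5S)-2-[(E)-2-bromoethenyl]-3-chloro-2-methyl-5-(prop-1-en-2-yl)oxolane
Product: 16 (2S,3S,5S)-2-[(E)-2-bromoethenyl]-3-chloro-5-(3-chloroprop-1-en-2-yl)-2-methyloxolane
Conditions: Ca(OCl)2, CO2 (solid), CH2Cl2–H2O, 0 °C
Reagents that add atoms: calcium hypochlorite, [Ca+2].[O-]Cl.[O-]Cl
Why: Ene-type allylic chlorination by hypochlorous acid, in which electrophilic chlorine adds to the terminal carbon of the electron-rich 1,1-disubstituted alkene and a methyl hydrogen is lost, puts the C8 chlorine in place before any bromine sits on C7, while the halogen-deactivated bromovinyl group stays untouched.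

Step 12
Reactants: 16 (2S,3S,5S)-2-[(E)-2-bromoethenyl]-3-chloro-5-(3-chloroprop-1-en-2-yl)-2-methyloxolane
Product: 18 1-[(2S,4S,5S)-5-[(E)-2-bromoethenyl]-4-chloro-5-methyloxolan-2-yl]-2-chloroethan-1-one, via secondary ozonide 17 (not isolated)
Conditions: O3, CH2Cl2, −78 °C (Sudan Red 7B as end-point dye); then Me2S, −78 °C → rt
Reagents that add atoms: ozone, [O-][O+]=O
Why: Ozonolysis with reductive work-up cleaves the 1,1-disubstituted alkene ahead of the bromoalkene, which is deactivated by bromine and by the neighbouring quaternary ether carbon, the dye stopping the ozone flow in time.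

Step 13
Reactants: 18 1-[(2S,4S,5S)-5-[(E)-2-bromoethenyl]-4-chloro-5-methyloxolan-2-yl]-2-chloroethan-1-one; 19 methylmagnesium bromide
Product: 20 (2S)-2-[(2S,4S,5S)-5-[(E)-2-bromoethenyl]-4-chloro-5-methyloxolan-2-yl]-1-chloropropan-2-ol
Conditions: MeMgBr (Et2O), CH2Cl2, −78 °C; then 1 M aq. HCl, −78 → 0 °C
Reagents that add atoms: none
Why: Chelation-controlled (Cram chelate) Grignard addition, in which magnesium bridges the ring oxygen and the carbonyl oxygen and methyl adds to the face of the chelate that carries the C6 hydrogen, away from the ring CH2, sets the C7 carbinol as S, and the cold quench keeps the chlorohydrin from closing to an oxirane.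

Step 14
Reactants: 20 (2S)-2-[(2S,4S,5S)-5-[(E)-2-bromoethenyl]-4-chloro-5-methyloxolan-2-yl]-1-chloropropan-2-ol
Product: 21 (2S,3S,5S)-2-[(E)-2-bromoethenyl]-5-[(2S)-2-bromo-1-chloropropan-2-yl]-3-chloro-2-methyloxolane
Conditions: HBr (33% in AcOH), CH2Cl2, 0 °C
Reagents that add atoms: hydrogen bromide, Br
Why: Substitution of a tertiary β-chloro alcohol by HBr with neighbouring-group participation (halohydrin to vicinal dihalide), in which loss of water from C7 is assisted by the anti-periplanar C8 chlorine or the ring oxygen and bromide opens the bridged ion at the tertiary carbon on the face that water left, so that C7 keeps its configuration and the chlorines at C4 and C8 are not disturbed.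

**Compound list**

1 | methacrolein (2-methylprop-2-enal) | C=C(C)C=O | starting material
2 | (−)-B-allyldiisopinocampheylborane, both isopinocampheyl groups from (+)-α-pinene | C=CCB([C@@H]1C[C@@H]2C[C@H]([C@H]1C)C2(C)C)[C@@H]1C[C@@H]2C[C@H]([C@H]1C)C2(C)C | starting material
3 | diisopinocampheylborinate of (S)-2-methylhexa-1,5-dien-3-ol | C=C(C)[C@@H](OB([C@@H]1C[C@@H]2C[C@H]([C@H]1C)C2(C)C)[C@@H]1C[C@@H]2C[C@H]([C@H]1C)C2(C)C)CC=C | intermediate
4 | (S)-2-methylhexa-1,5-dien-3-ol | C=C(C)[C@@H](O)CC=C | intermediate
5 | (S)-tert-butyldimethyl[(2-methylhexa-1,5-dien-3-yl)oxy]silane | C=C(C)[C@@H](O[Si](C)(C)C(C)(C)C)CC=C | intermediate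
6 | (2E,5S)-5-[(tert-butyldimethylsilyl)oxy]-2,6-dimethylhepta-2,6-dienal | C=C(C)[C@@H](O[Si](C)(C)C(C)(C)C)C/C=C(\C)C=O | intermediate
7 | (2E,5S)-5-[(tert-butyldimethylsilyl)oxy]-2,6-dimethylhepta-2,6-dien-1-ol | C=C(C)[C@@H](O[Si](C)(C)C(C)(C)C)C/C=C(\C)CO | intermediate
8 | [(2R,3R)-3-[(2S)-2-[(tert-butyldimethylsilyl)oxy]-3-methylbut-3-en-1-yl]-2-methyloxiran-2-yl]methanol | C=C(C)[C@@H](O[Si](C)(C)C(C)(C)C)C[C@H]1O[C@]1(C)CO | intermediate
9 | (2S,3R)-3-[(2S)-2-[(tert-butyldimethylsilyl)oxy]-3-methylbut-3-en-1-yl]-2-methyloxirane-2-carbaldehyde | C=C(C)[C@@H](O[Si](C)(C)C(C)(C)C)C[C@H]1O[C@]1(C)C=O | intermediate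
10 | bromoform | BrC(Br)Br | starting material
11 | tert-butyl{[(2S)-1-[(2R,3R)-3-[(E)-2-bromoethenyl]-3-methyloxiran-2-yl]-3-methylbut-3-en-2-yl]oxy}dimethylsilane | C=C(C)[C@@H](O[Si](C)(C)C(C)(C)C)C[C@H]1O[C@]1(C)/C=C/Br | intermediate
12 | (2S)-1-[(2R,3R)-3-[(E)-2-bromoethenyl]-3-methyloxiran-2-yl]-3-methylbut-3-en-2-ol (key-step precursor) | C=C(C)[C@@H](O)C[C@H]1O[C@]1(C)/C=C/Br | intermediate
13 | (2S,3R,5S)-2-[(E)-2-bromoethenyl]-2-methyl-5-(prop-1-en-2-yl)oxolan-3-ol (key-step product; hydroxyl trans to both arms) | C=C(C)[C@@H]1C[C@@H](O)[C@](C)(/C=C/Br)O1 | intermediate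
14 | (2S,3R,5S)-2-[(E)-2-bromoethenyl]-2-methyl-5-(prop-1-en-2-yl)oxolan-3-yl trifluoromethanesulfonate | C=C(C)[C@@H]1C[C@@H](OS(=O)(=O)C(F)(F)F)[C@](C)(/C=C/Br)O1 | intermediate
15 | (2S,3S,5S)-2-[(E)-2-bromoethenyl]-3-chloro-2-methyl-5-(prop-1-en-2-yl)oxolane | C=C(C)[C@@H]1C[C@H](Cl)[C@](C)(/C=C/Br)O1 | intermediate
16 | (2S,3S,5S)-2-[(E)-2-bromoethenyl]-3-chloro-5-(3-chloroprop-1-en-2-yl)-2-methyloxolane | C=C(CCl)[C@@H]1C[C@H](Cl)[C@](C)(/C=C/Br)O1 | intermediate
17 | secondary ozonide (1,2,4-trioxolane) of 16, mixture at the trioxolane carbon | ClCC1(OOCO1)[C@@H]1C[C@H](Cl)[C@](C)(/C=C/Br)O1 | intermediate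
18 | 1-[(2S,4S,5S)-5-[(E)-2-bromoethenyl]-4-chloro-5-methyloxolan-2-yl]-2-chloroethan-1-one | ClCC(=O)[C@@H]1C[C@H](Cl)[C@](C)(/C=C/Br)O1 | intermediate
19 | methylmagnesium bromide | C[Mg]Br | starting material
20 | (2S)-2-[(2S,4S,5S)-5-[(E)-2-bromoethenyl]-4-chloro-5-methyloxolan-2-yl]-1-chloropropan-2-ol | C[C@@](O)(CCl)[C@@H]1C[C@H](Cl)[C@](C)(/C=C/Br)O1 | intermediate
21 | (2S,3S,5S)-2-[(E)-2-bromoethenyl]-5-[(2S)-2-bromo-1-chloropropan-2-yl]-3-chloro-2-methyloxolane (CNP0172541.1) | C[C@@](Br)(CCl)[C@@H]1C[C@H](Cl)[C@](C)(/C=C/Br)O1 | target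

**Step count and risk**

Total steps: 14. Longest linear sequence: 14 steps, from 1 to 21. The key step is judged safer than the three below, because C3 is both tertiary and allylic and the only competing closure would give an oxetane.

Most likely to fail, first: step 14. The ionisation at C7 may run without effective bridging, so that bromide returns from either face and the configuration at C7 is lost. The cation may also lose a proton, take a hydride from C6, or be opened at C6 after bridging by the ring oxygen, which enlarges the ring. The fallback sets out from 15 and comes back at 21, and it makes the C7–Br bond by an SN2-like opening with no free cation. Ozonolysis of the isopropenyl group of 15 (O3, CH2Cl2, −78 °C; Me2S) gives, through the secondary ozonide F1, the methyl ketone F2. Chloromethyllithium, made in the flask from ICH2Cl and MeLi·LiBr at −78 °C, adds under the same chelation control as in step 13, and the lithium alkoxide of the chlorohydrin F3 closes on warming to the oxirane F4, whose C7 oxygen has the configuration opposite to that of 20. HBr in CH2Cl2 at −40 °C opens the oxirane at the tertiary C7 with inversion to the bromohydrin F5, and PPh3 with CCl4 turns its primary alcohol into the chloride 21. This line is held in reserve because bromide may prefer the unhindered C8 of the oxirane and because the β-bromo alcohol may rearrange through a bromonium ion during the chlorination.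

Second: step 10. Displacement at C4, a secondary carbon beside the quaternary C3, may be too slow. Loss of a C5 proton (elimination to the dihydrofuran) or migration of the anti-periplanar bromovinyl group from C3 to C4 as the triflate ionises could then take over. The fallback sets out from 13 and comes back at 15 without a sulfonate: Appel-type deoxychlorination with tri-n-octylphosphine and CCl4 in toluene at 70 °C, in which the oxyphosphonium chloride ion pair collapses with inversion under neutral conditions; no compound outside the list is made (F0).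

Third: step 7. The chromium reagent may add slowly to the hindered aldehyde, so that Lewis-acidic trivalent chromium and bromide open the oxirane, and E/Z control may erode at the temperature the bromo reagent needs. The fallback sets out from 9 and comes back at 11. Seyferth–Gilbert homologation with dimethyl (1-diazo-2-oxopropyl)phosphonate, K2CO3 and MeOH gives the alkynyl epoxide F6. Hydrozirconation with Cp2Zr(H)Cl in THF then gives the (E)-alkenylzirconocene chloride F7, which is not isolated and is brominated with N-bromosuccinimide with retention to give 11.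

Further compounds

F1 | step 14 | secondary ozonide (1,2,4-trioxolane) of 15, not isolated | CC1(OOCO1)[C@@H]1C[C@H](Cl)[C@](C)(/C=C/Br)O1
F2 | step 14 | 1-[(2S,4S,5S)-5-[(E)-2-bromoethenyl]-4-chloro-5-methyloxolan-2-yl]ethan-1-one | CC(=O)[C@@H]1C[C@H](Cl)[C@](C)(/C=C/Br)O1
F3 | step 14 | lithium (2R)-2-[(2S,4S,5S)-5-[(E)-2-bromoethenyl]-4-chloro-5-methyloxolan-2-yl]-1-chloropropan-2-olate, not isolated | C[C@](O[Li])(CCl)[C@@H]1C[C@H](Cl)[C@](C)(/C=C/Br)O1
F4 | step 14 | (2S,3S,5S)-2-[(E)-2-bromoethenyl]-3-chloro-2-methyl-5-[(2S)-2-methyloxiran-2-yl]oxolane | C[C@]1(CO1)[C@@H]2C[C@H](Cl)[C@](C)(/C=C/Br)O2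
F5 | step 14 | (2R)-2-bromo-2-[(2S,4S,5S)-5-[(E)-2-bromoethenyl]-4-chloro-5-methyloxolan-2-yl]propan-1-ol | C[C@@](Br)(CO)[C@@H]1C[C@H](Cl)[C@](C)(/C=C/Br)O1
F0 | step 10 | none | none
F6 | step 7 | tert-butyl{[(2S)-1-[(2R,3R)-3-ethynyl-3-methyloxiran-2-yl]-3-methylbut-3-en-2-yl]oxy}dimethylsilane | C=C(C)[C@@H](O[Si](C)(C)C(C)(C)C)C[C@H]1O[C@]1(C)C#C
F7 | step 7 | (E)-alkenylzirconocene chloride from F6, not isolated | C=C(C)[C@@H](O[Si](C)(C)C(C)(C)C)C[C@H]1O[C@]1(C)/C=C/[Zr](Cl)(C2C=CC=C2)C2C=CC=C2
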